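Each incoming ligand taken up frees one leaving ligand, so in these flasks the two ligands together stay at 58.0 mM.

    complex with one exchanged + incoming ligand ⇌ leaving ligand + complex with two exchanged (K1 = 4.2, k1 = 0.098 /M/s)
    complex with two exchanged → over-reaction product (k2 = 0.0013 /s)
    starting complex + incoming ligand ⇌ leaving ligand + complex with one exchanged (K3 = 13, k3 = 1.6 /M/s)

| flask | starting complex | incoming ligand | leaving ligand | time |
|---|---|---|---|---|
| red | 10 mM | 18.0 mM | 40.0 mM | 6.0 min |
| amber | 20 mM | 18.0 mM | 40.0 mM | 6.0 min |
| ochre | 40 mM | 18.0 mM | 40.0 mM | 6.0 min |

1. amount of complex with two exchanged at the end, in percent of the starting complex charged for red, amber, ochre, in this order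
2. the shape of the row from first to last (rises, then falls / rises all the way / falls, then rises / falls all the way / hardly changes)

- "hardly changes" means that all values lie within two and a half points (for a concentration: within two and a half percent of the largest)
- run time (red): 6.0 min

Turn the question round. With its way back and the loss to over-reaction product set aside, a level or rising row needs the second exchange to work forward on each charged complex at least as fast in ochre as in red. That forward rate per charged complex is its forward constant times free incoming ligand times the exchanged share of the charge. In logarithms, those factors add.

With the red charges, the forward rates alone halve the starting complex in 0.40 min and the complex with one exchanged in 6.5 min, so in red the first exchange runs forward faster than the second. The first exchange is therefore treated as a pre-equilibrium. With the second exchange left aside, the invariant leaves one unknown, the ligand turned over, and setting the quotient equal to 13 gives a quadratic. Its root is 7.43 mM in red, 12.0 mM in amber and 15.3 mM in ochre. In this reckoning, free incoming ligand is then 10.6 mM, 6.00 mM and 2.65 mM.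

The forward constant, free ligand, exchanged share and run time multiply to the second-exchange budget, the fraction of the charge turned over if those levels held. It is 27.7 % in red, 12.7 % in amber and 3.59 % in ochre. A level row needs equal logarithms, yet ochre lies 0.887 powers of ten below red: 0.602 from free ligand and 0.287 from the share. This reckoning commits to a row that falls all the way.

The forecast gave 13.5 %, 6.3 % and 2 %, a row that falls all the way, since “More starting complex consumes the limited incoming ligand in the first step”. The simulation gives 13.6 %, 6.46 % and 2.07 %, a row that falls all the way.

Complex with two exchanged and over-reaction product together reach 17.4 % in red against the budget of 27.7 %, and 2.71 % in ochre against 3.59 %. The using up of incoming ligand is a part of what pulls red and ochre apart. Runs that keep incoming ligand at its charge reach 25.7 % in red and 21.9 % in ochre, so their gap is narrower than the real one: 3.8 percentage points instead of 12 points.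

(The numbers of this flask are assumed; no experiment stands behind them.)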